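## Retrosynthetic overview

1. **Feature.** Ring A carries oxygen on C5, C6, C7 and C8a and hydrogen on C8. With the C4–C4a bond removed and the same group on O5 and O7, it becomes a mirror-symmetric 3,5-bis(benzyloxy)-4-methoxyphenoxy unit whose two ortho carbons (future C4a and C8) are identical.
2. **Ring C** is cut first at C4–C4a (intramolecular Friedel–Crafts acylation of a Z 3-aryloxy-3-arylacrylic acid). It is then cut at O1–C2 (oxa-Michael addition of the phenol to an arylpropiolate).
3. **After closure** the C4 carbonyl breaks the symmetry, because only the peri O5 can chelate with it. O5 is debenzylated and methylated, while O7 and the ring B oxygen stay benzylated until a final hydrogenolysis.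
4. **Fragments.** The phenol comes from methyl 3,5-dihydroxy-4-methoxybenzoate (benzylation, reduction, oxidation, Baeyer–Villiger). The propiolate comes from 3-hydroxy-4,5-dimethoxybenzaldehyde (benzylation, Corey–Fuchs, trapping with ethyl chloroformate).
5. **Ring order.** Rings A and B are bought as benzenes. Ring C is the only ring made, and it is closed after the two arenes are joined through O1–C2.

Key step: step 11

Assumption: compounds 1 and 7 are taken as catalogue items, and any minor E isomer of 12 or 13 is carried forward because the push–pull alkene can equilibrate under the acidic ring closure.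

## Route

Step 1
Reactants: 1 methyl 3,5-dihydroxy-4-methoxybenzoate
Product: 2 methyl 3,5-bis(benzyloxy)-4-methoxybenzoate
Conditions: BnBr (2.3 equiv), K2CO3, DMF, 60 °C
Reagents that add atoms: benzyl bromide, BrCc1ccccc1
Why: Williamson ether synthesis: carbonate deprotonates both phenols, which displace bromide from the SN2-reactive benzyl bromide, and the ester and the methoxy group are inert under these conditions.

Step 2
Reactants: 2 methyl 3,5-bis(benzyloxy)-4-methoxybenzoate
Product: 3 [3,5-bis(benzyloxy)-4-methoxyphenyl]methanol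
Conditions: LiAlH4, THF, 0 °C to rt; aqueous work-up
Reagents that add atoms: none
Why: LiAlH4 reduction of an aromatic ester to the primary benzylic alcohol, to which aryl methyl and aryl benzyl ethers are inert.

Step 3
Reactants: 3 [3,5-bis(benzyloxy)-4-methoxyphenyl]methanol
Product: 4 3,5-bis(benzyloxy)-4-methoxybenzaldehyde
Conditions: activated MnO2 (excess), CH2Cl2, rt
Reagents that add atoms: none
Why: Activated MnO2 oxidises benzylic alcohols selectively and stops at the aldehyde, so neither over-oxidation nor attack on the benzyl ether CH2 groups is expected.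

Step 4
Reactants: 4 3,5-bis(benzyloxy)-4-methoxybenzaldehyde
Product: 5 3,5-bis(benzyloxy)-4-methoxyphenyl formate
Conditions: mCPBA (1.3 equiv), CH2Cl2, 0 °C to rt
Reagents that add atoms: meta-chloroperoxybenzoic acid, O=C(OO)c1cccc(Cl)c1
Why: Baeyer–Villiger oxidation of an electron-rich benzaldehyde: in the Criegee adduct the aryl group, supported by the para methoxy oxygen, migrates to oxygen in preference to hydride, as is general for 3,4,5-trialkoxybenzaldehydes.

Step 5
Reactants: 5 3,5-bis(benzyloxy)-4-methoxyphenyl formate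
Product: 6 3,5-bis(benzyloxy)-4-methoxyphenol
Conditions: K2CO3 (0.2 equiv), MeOH, 0 °C to rt, argon
Reagents that add atoms: none
Why: Base-catalysed transesterification: aryl formates are very labile esters, so catalytic carbonate in methanol passes the formyl group to the solvent without touching any ether, and exclusion of air protects the oxidation-prone phenol.

Step 6
Reactants: 7 3-hydroxy-4,5-dimethoxybenzaldehyde
Product: 8 3-(benzyloxy)-4,5-dimethoxybenzaldehyde
Conditions: BnBr (1.2 equiv), K2CO3, DMF, rt to 50 °C
Reagents that add atoms: benzyl bromide, BrCc1ccccc1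
Why: Williamson ether synthesis on the only free phenol, with a non-enolisable aldehyde that tolerates carbonate.

Step 7
Reactants: 8 3-(benzyloxy)-4,5-dimethoxybenzaldehyde
Product: 9 1-(benzyloxy)-5-(2,2-dibromoethenyl)-2,3-dimethoxybenzene
Conditions: CBr4 (2 equiv), PPh3 (4 equiv), CH2Cl2, 0 °C
Reagents that add atoms: carbon tetrabromide, BrC(Br)(Br)Br
Why: First stage of the Corey–Fuchs sequence (Ramirez olefination): the ylide Ph3P=CBr2 made from CBr4 and PPh3 olefinates the aldehyde in a Wittig reaction under neutral conditions that leave the ethers alone.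

Step 8
Reactants: 9 1-(benzyloxy)-5-(2,2-dibromoethenyl)-2,3-dimethoxybenzene
Product: 11 ethyl 3-[3-(benzyloxy)-4,5-dimethoxyphenyl]prop-2-ynoate, via lithium arylacetylide 10 (not isolated)
Conditions: n-BuLi (2.1 equiv), THF, −78 to 0 °C; then ClCO2Et, −78 °C to rt
Reagents that add atoms: ethyl chloroformate, CCOC(=O)Cl
Why: Second stage of the Corey–Fuchs sequence: bromine–lithium exchange, loss of LiBr with a 1,2-shift (Fritsch–Buttenberg–Wiechell type) and deprotonation by the second equivalent of n-BuLi give acetylide 10, which the chloroformate C-acylates at low temperature faster than the product ester can react further.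

Step 9
Reactants: 6 3,5-bis(benzyloxy)-4-methoxyphenol; 11 ethyl 3-[3-(benzyloxy)-4,5-dimethoxyphenyl]prop-2-ynoate
Product: 12 ethyl (Z)-3-[3,5-bis(benzyloxy)-4-methoxyphenoxy]-3-[3-(benzyloxy)-4,5-dimethoxyphenyl]prop-2-enoate
Conditions: Cs2CO3 (0.5 equiv), dry DMF, 80 °C, argon
Reagents that add atoms: none
Why: Base-mediated oxa-Michael addition forming O1–C2: the phenoxide adds through oxygen to the β-carbon of the alkynoate and the resulting anion is protonated anti to the incoming oxygen, which places aryloxy and ester groups on the same side (Z), the isomer that also keeps the bulkier aryl ring trans to the ester.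

Step 10
Reactants: 12 ethyl (Z)-3-[3,5-bis(benzyloxy)-4-methoxyphenoxy]-3-[3-(benzyloxy)-4,5-dimethoxyphenyl]prop-2-enoate
Product: 13 (Z)-3-[3,5-bis(benzyloxy)-4-methoxyphenoxy]-3-[3-(benzyloxy)-4,5-dimethoxyphenyl]prop-2-enoic acid
Conditions: LiOH (3 equiv), THF/EtOH/H2O, rt; then 1 M HCl, 0 °C, product kept cold and used promptly
Reagents that add atoms: lithium hydroxide, [Li+].[OH-]
Why: Ester saponification by acyl–oxygen cleavage: the β-oxygen makes the acrylate a vinylogous carbonate that resists conjugate attack by hydroxide, and a cold, brief acidification avoids enol ether hydrolysis and decarboxylation.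

Step 11
Reactants: 13 (Z)-3-[3,5-bis(benzyloxy)-4-methoxyphenoxy]-3-[3-(benzyloxy)-4,5-dimethoxyphenyl]prop-2-enoic acid
Product: 15 5,7-bis(benzyloxy)-2-[3-(benzyloxy)-4,5-dimethoxyphenyl]-6-methoxy-4H-chromen-4-one, via mixed trifluoroacetic anhydride 14 (not isolated)
Conditions: TFAA (2 equiv), dry CH2Cl2, 0 °C to rt
Reagents that add atoms: none
Why: TFAA turns the acid into mixed anhydride 14, whose acyl carbon (or the acylium ion formed by loss of trifluoroacetate) is attacked by the adjacent ortho carbon of the aryloxy ring, and proton loss from the arenium ion restores ring A and leaves the 4-pyranone, so C4–C4a is the only bond made. The closest known reaction is the Ruhemann-type flavone synthesis, the intramolecular Friedel–Crafts acylation of β-aryloxycinnamic acids, and TFAA activation is the variant commonly used to close 2-aryloxybenzoic acids to xanthones. Ring C closes in a 6-exo-trig mode at the acyl C=O, with the arene double bond inside the new ring, onto the O1–C2 link already in place. No stereocentre is formed and the Z alkene geometry disappears into the ring. Site selectivity on ring A is secured because the two ortho carbons are interchanged by the mirror plane through O1–C8a and C6–OMe and the para carbon is occupied, while the attacked carbon is ortho to O1, ortho to one benzyloxy group and para to the other, hence nucleophilic enough for an anhydride without a strong Lewis acid, which spares the benzyl ethers and the enol ether. Ring A is preferred over ring B because the Z geometry holds the acyl group beside the aryloxy ring, whereas attack on ring B would need the E isomer and a strained five-membered indenone, and partial loss of the O5 benzyl group does no harm since step 12 removes it.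

Step 12
Reactants: 15 5,7-bis(benzyloxy)-2-[3-(benzyloxy)-4,5-dimethoxyphenyl]-6-methoxy-4H-chromen-4-one
Product: 16 7-(benzyloxy)-2-[3-(benzyloxy)-4,5-dimethoxyphenyl]-5-hydroxy-6-methoxy-4H-chromen-4-one
Conditions: MgBr2·OEt2 (3 equiv), toluene/Et2O, 80 °C; then 1 M HCl
Reagents that add atoms: none
Why: Chelation-directed ether cleavage: magnesium binds the C4 carbonyl and the peri O5 in a six-membered chelate and so activates only this benzyl–oxygen bond to SN2 attack by bromide, the known behaviour of MgBr2 toward aryl benzyl ethers ortho to a carbonyl group, whereas the O7 and ring B benzyl ethers cannot chelate.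

Step 13
Reactants: 16 7-(benzyloxy)-2-[3-(benzyloxy)-4,5-dimethoxyphenyl]-5-hydroxy-6-methoxy-4H-chromen-4-one
Product: 17 7-(benzyloxy)-2-[3-(benzyloxy)-4,5-dimethoxyphenyl]-5,6-dimethoxy-4H-chromen-4-one
Conditions: Me2SO4 (3 equiv), K2CO3 (excess), acetone, reflux, prolonged
Reagents that add atoms: dimethyl sulfate, COS(=O)(=O)OC
Why: Williamson-type O-methylation: the hydrogen-bonded, flanked 5-hydroxyl is a poor nucleophile, but excess dimethyl sulfate and carbonate in refluxing acetone is the standard way to methylate 5-hydroxyflavones, and no other free hydroxyl competes.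

Step 14
Reactants: 17 7-(benzyloxy)-2-[3-(benzyloxy)-4,5-dimethoxyphenyl]-5,6-dimethoxy-4H-chromen-4-one
Product: 18 7,5'-dihydroxy-5,6,3',4'-tetramethoxyflavone
Conditions: H2 (1 atm), Pd/C (10 wt% Pd), THF/MeOH, rt
Reagents that add atoms: none
Why: Catalytic hydrogenolysis of the two aryl benzyl ethers over Pd/C: benzylic C–O cleavage is much faster than reduction of the conjugated C2–C3 double bond of a flavone at one atmosphere, so the reaction is stopped after uptake of two equivalents of hydrogen.

## Compound list

1 | methyl 3,5-dihydroxy-4-methoxybenzoate | COC(=O)c1cc(O)c(OC)c(O)c1 | starting material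
2 | methyl 3,5-bis(benzyloxy)-4-methoxybenzoate | COC(=O)c1cc(OCc2ccccc2)c(OC)c(OCc2ccccc2)c1 | intermediate
3 | [3,5-bis(benzyloxy)-4-methoxyphenyl]methanol | OCc1cc(OCc2ccccc2)c(OC)c(OCc2ccccc2)c1 | intermediate
4 | 3,5-bis(benzyloxy)-4-methoxybenzaldehyde | O=Cc1cc(OCc2ccccc2)c(OC)c(OCc2ccccc2)c1 | intermediate
5 | 3,5-bis(benzyloxy)-4-methoxyphenyl formate | O=COc1cc(OCc2ccccc2)c(OC)c(OCc2ccccc2)c1 | intermediate
6 | 3,5-bis(benzyloxy)-4-methoxyphenol | Oc1cc(OCc2ccccc2)c(OC)c(OCc2ccccc2)c1 | intermediate
7 | 3-hydroxy-4,5-dimethoxybenzaldehyde | O=Cc1cc(O)c(OC)c(OC)c1 | starting material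
8 | 3-(benzyloxy)-4,5-dimethoxybenzaldehyde | O=Cc1cc(OCc2ccccc2)c(OC)c(OC)c1 | intermediate
9 | 1-(benzyloxy)-5-(2,2-dibromoethenyl)-2,3-dimethoxybenzene | BrC(Br)=Cc1cc(OCc2ccccc2)c(OC)c(OC)c1 | intermediate
10 | lithium [3-(benzyloxy)-4,5-dimethoxyphenyl]acetylide | [Li]C#Cc1cc(OCc2ccccc2)c(OC)c(OC)c1 | intermediate (not isolated)
11 | ethyl 3-[3-(benzyloxy)-4,5-dimethoxyphenyl]prop-2-ynoate | CCOC(=O)C#Cc1cc(OCc2ccccc2)c(OC)c(OC)c1 | intermediate
12 | ethyl (Z)-3-[3,5-bis(benzyloxy)-4-methoxyphenoxy]-3-[3-(benzyloxy)-4,5-dimethoxyphenyl]prop-2-enoate | CCOC(=O)/C=C(\Oc1cc(OCc2ccccc2)c(OC)c(OCc2ccccc2)c1)c1cc(OCc2ccccc2)c(OC)c(OC)c1 | intermediate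
13 | (Z)-3-[3,5-bis(benzyloxy)-4-methoxyphenoxy]-3-[3-(benzyloxy)-4,5-dimethoxyphenyl]prop-2-enoic acid | OC(=O)/C=C(\Oc1cc(OCc2ccccc2)c(OC)c(OCc2ccccc2)c1)c1cc(OCc2ccccc2)c(OC)c(OC)c1 | intermediate
14 | (Z)-3-[3,5-bis(benzyloxy)-4-methoxyphenoxy]-3-[3-(benzyloxy)-4,5-dimethoxyphenyl]prop-2-enoic trifluoroacetic anhydride | O=C(OC(=O)C(F)(F)F)/C=C(\Oc1cc(OCc2ccccc2)c(OC)c(OCc2ccccc2)c1)c1cc(OCc2ccccc2)c(OC)c(OC)c1 | intermediate (not isolated)
15 | 5,7-bis(benzyloxy)-2-[3-(benzyloxy)-4,5-dimethoxyphenyl]-6-methoxy-4H-chromen-4-one | COc1cc(-c2cc(=O)c3c(OCc4ccccc4)c(OC)c(OCc4ccccc4)cc3o2)cc(OCc2ccccc2)c1OC | intermediate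
16 | 7-(benzyloxy)-2-[3-(benzyloxy)-4,5-dimethoxyphenyl]-5-hydroxy-6-methoxy-4H-chromen-4-one | COc1cc(-c2cc(=O)c3c(O)c(OC)c(OCc4ccccc4)cc3o2)cc(OCc2ccccc2)c1OC | intermediate
17 | 7-(benzyloxy)-2-[3-(benzyloxy)-4,5-dimethoxyphenyl]-5,6-dimethoxy-4H-chromen-4-one | COc1cc(-c2cc(=O)c3c(OC)c(OC)c(OCc4ccccc4)cc3o2)cc(OCc2ccccc2)c1OC | intermediate
18 | 7,5'-dihydroxy-5,6,3',4'-tetramethoxyflavone | COc1cc(-c2cc(=O)c3c(OC)c(OC)c(O)cc3o2)cc(O)c1OC | target

## Step count and risks

Total step count: 14. Longest linear sequence: 11 steps (steps 1–5, then 9–14). The ring B branch (steps 6–8) is convergent.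

**Step 11 (ring closure).**
- Risks: the trifluoroacetic acid released during activation may strip or shift benzyl groups on the very electron-rich rings. The free ortho carbon may be trifluoroacetylated. Traces of water may hydrolyse the enol ether before closure.
- Fallback: the polarity of ring A is inverted so that no acid is needed, while the same C4–C4a bond is still formed.
- It sets out from 6, which is mono-iodinated at one of its two equivalent ortho carbons (N-iodosuccinimide, CH2Cl2, low temperature) to give 3,5-bis(benzyloxy)-2-iodo-4-methoxyphenol F1.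
- F1 is added to 11 under the conditions of step 9 to give ethyl (Z)-3-[3,5-bis(benzyloxy)-2-iodo-4-methoxyphenoxy]-3-[3-(benzyloxy)-4,5-dimethoxyphenyl]prop-2-enoate F2.
- Iodine–magnesium exchange with i-PrMgCl·LiCl (1.05 equiv, THF, −30 °C) gives the arylmagnesium chloride F3.
- On warming, F3 attacks its own ester carbonyl and expels ethoxide. The route is rejoined at 15.

**Step 9 (oxa-Michael addition).**
- Risks: conjugate addition to a β-aryl alkynoate may be slow. The ambident, phloroglucinol-like phenoxide may attack through carbon. The phenoxide may be oxidised by air, and geometric mixtures may form.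
- Fallback: addition to the alkyne is replaced by substitution at a vinyl halide.
- It sets out from 11, which is hydroiodinated by anti addition (NaI, AcOH, heat) to give ethyl (Z)-3-[3-(benzyloxy)-4,5-dimethoxyphenyl]-3-iodoprop-2-enoate F4.
- F4 is coupled with 6 in an Ullmann-type vinyl C–O coupling that retains geometry (CuI, N,N-dimethylglycine, Cs2CO3, dioxane, 90 °C). The route is rejoined at 12.
- Competing dehydroiodination only regenerates 11.

**Step 12 (selective debenzylation at O5).**
- Risks: crowding by the 6-methoxy group may slow the cleavage. Forcing the reaction may cost further benzyl groups, or may cause demethylation at O6 once the chelate has formed.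
- Fallback: the peri effect is used in the opposite sense.
- It sets out from 15, whose three benzyl ethers are all hydrogenolysed (H2, Pd/C) to give 5,7-dihydroxy-2-(3-hydroxy-4,5-dimethoxyphenyl)-6-methoxy-4H-chromen-4-one F5.
- Benzylation with about two equivalents of BnBr (K2CO3, acetone, rt) then takes the acidic 7-hydroxyl and the ring B hydroxyl. The hydrogen-bonded 5-hydroxyl is left free, and the route is rejoined at 16.

## Further compounds

F1 | step 11 | 3,5-bis(benzyloxy)-2-iodo-4-methoxyphenol | Oc1cc(OCc2ccccc2)c(OC)c(OCc2ccccc2)c1I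
F2 | step 11 | ethyl (Z)-3-[3,5-bis(benzyloxy)-2-iodo-4-methoxyphenoxy]-3-[3-(benzyloxy)-4,5-dimethoxyphenyl]prop-2-enoate | CCOC(=O)/C=C(\Oc1cc(OCc2ccccc2)c(OC)c(OCc2ccccc2)c1I)c1cc(OCc2ccccc2)c(OC)c(OC)c1
F3 | step 11 | arylmagnesium chloride derived from F2 by iodine–magnesium exchange | CCOC(=O)/C=C(\Oc1cc(OCc2ccccc2)c(OC)c(OCc2ccccc2)c1[Mg]Cl)c1cc(OCc2ccccc2)c(OC)c(OC)c1
F4 | step 9 | ethyl (Z)-3-[3-(benzyloxy)-4,5-dimethoxyphenyl]-3-iodoprop-2-enoate | CCOC(=O)/C=C(\I)c1cc(OCc2ccccc2)c(OC)c(OC)c1
F5 | step 12 | 5,7-dihydroxy-2-(3-hydroxy-4,5-dimethoxyphenyl)-6-methoxy-4H-chromen-4-one | COc1cc(-c2cc(=O)c3c(O)c(OC)c(O)cc3o2)cc(O)c1OC
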